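**Retrosynthetic overview**

1. Core numbering used below: C1 = aroyl-bearing bridgehead, C2–C3–C4 = enolised diketone bridge (C3 prenylated), C5 = lavandulyl-bearing bridgehead, C6 = CH2, C7 = prenyl-bearing CH, C8 = CMe2, C9 = bridging C=O. Target 22 ⇐ bis-silyl ether 21 ⇐ (two Wittig reactions) bicyclic C7-aldehyde 18; the aromatic ring is bought.
2. Key disconnection of 18: ring B at C1–C9 and C7–C8, ring A at C2–C3. This leads to two acyclic pieces: enol silane 9 (C3–C7 and C9, with the C5 quaternary centre) and alkylidene β-keto ester 15 (C1, C2, C8, aroyl). Ring B closes first and ring A second, in one flask.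
3. Enabling feature: C1 lies between the aroyl carbonyl and the C2 carbonyl and carries the quaternary C8, so C8=C1 is a 1,3-dicarbonyl-activated acceptor and C1 re-emerges as an enolate. C9 is a carboxyl carbon on quaternary C5 and is 1,4-related to the nucleophilic C7 through C5–C6. Ring B (C1, C8, C7, C6, C5, C9) is therefore a formal [4+2] Michael/Dieckmann annulation, and the C4 ketone/C2 ester pair then closes ring A (C1, C2, C3, C4, C5, C9).
4. 9 ⇐ methyl acetoacetate + prenyl bromide + (S)-lavandulol + acrolein. The lavandulyl centre is bought, C5 is set by a catalytic asymmetric Michael addition, and C1 and C7 are relayed from C5 in the key step.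
5. 15 ⇐ methyl 3,4-dihydroxybenzoate + methyl acetate + acetone (silylation, Claisen condensation, Knoevenagel condensation).

Key step: step 9

Remark on the chemistry: (S)-lavandulol (4) is taken as a purchasable single enantiomer. The CIP label of the lavandulyl centre changes from S (4, 5) to R (6 onwards) only because the substituent priorities change. The target is drawn as its C2-enol tautomer.

**Step 1**
Reactants: 1 methyl acetoacetate; 2 prenyl bromide
Product: 3 methyl 7-methyl-3-oxooct-6-enoate
Conditions: NaH, THF, 0 °C; n-BuLi, 0 °C; then 2, 0 → 23 °C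
Reagents that add atoms: none
Why: Alkylation of the acetoacetate dianion at its terminal, more nucleophilic carbon (dianion γ-alkylation) puts the future C3 prenyl group in place; no stereocentre is formed.

**Step 2**
Reactants: 4 (S)-lavandulol
Product: 5 (S)-lavandulyl iodide
Conditions: PPh3, I2, imidazole, CH2Cl2, 0 °C
Reagents that add atoms: iodine (II)
Why: Appel-type iodination of the primary alcohol proceeds by SN2 at the CH2 group and should leave the adjacent allylic stereocentre untouched.

**Step 3**
Reactants: 3 methyl 7-methyl-3-oxooct-6-enoate; 5 (S)-lavandulyl iodide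
Product: 6 methyl 2-lavandulyl-7-methyl-3-oxooct-6-enoate (C2 epimer mixture)
Conditions: NaH, THF–DMF (4:1), 0 → 50 °C
Reagents that add atoms: none
Why: SN2 C-alkylation of the soft sodium enolate of the β-keto ester by the primary iodide, where the weakly basic enolate should limit E2 loss of the allylic β-hydrogen; the new C–H stereocentre is not controlled and is erased in step 4.

**Step 4**
Reactants: 6 methyl 2-lavandulyl-7-methyl-3-oxooct-6-enoate; 7 acrolein
Product: 8 methyl (2S)-2-lavandulyl-7-methyl-3-oxo-2-(3-oxopropyl)oct-6-enoate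
Conditions: 9-O-(9-phenanthryl)cupreidine (10 mol %), 7 (3 equiv), CH2Cl2, −24 °C
Reagents that add atoms: none
Why: Asymmetric Michael addition under bifunctional cinchona-alkaloid catalysis (the quinuclidine deprotonates the β-keto ester, the C6′ phenol hydrogen-bonds acrolein) creates the C5 quaternary stereocentre; the cupreidine or the pseudo-enantiomeric cupreine catalyst is chosen for the (2S) product, and the minor C5 epimer is a diastereomer that can be removed by chromatography.

**Step 5**
Reactants: 8 methyl (2S)-2-lavandulyl-7-methyl-3-oxo-2-(3-oxopropyl)oct-6-enoate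
Product: 9 tert-butyldimethylsilyl enol ether of aldehyde 8 (E/Z mixture)
Conditions: TBSOTf (1.1 equiv), Et3N, CH2Cl2, −78 °C
Reagents that add atoms: tert-butyldimethylsilyl triflate, TBSOTf (CC(C)(C)[Si](C)(C)OS(=O)(=O)C(F)(F)F)
Why: Soft enolisation with a silyl triflate and a tertiary amine should convert the unhindered aldehyde into its enol silane faster than the ketone, whose carbonyl is shielded by the adjacent quaternary carbon; the enol geometry is irrelevant because C7 is equilibrated in step 9.

**Step 6**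
Reactants: 10 methyl 3,4-dihydroxybenzoate
Product: 11 methyl 3,4-bis(triisopropylsilyloxy)benzoate
Conditions: TIPSCl (2.5 equiv), imidazole, DMF, 40 °C
Reagents that add atoms: triisopropylsilyl chloride, TIPSCl (CC(C)[Si](Cl)(C(C)C)C(C)C)
Why: Silylation of both phenols; the triisopropylsilyl ethers should tolerate amide and alkoxide bases, Lewis acid, ylides and dilute acid and leave with fluoride at the end.

**Step 7**
Reactants: 11 methyl 3,4-bis(triisopropylsilyloxy)benzoate; 12 methyl acetate
Product: 13 methyl 3-[3,4-bis(triisopropylsilyloxy)phenyl]-3-oxopropanoate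
Conditions: LiN(i-Pr)2 (2.2 equiv), 12, THF, −78 °C; then 11, −78 → −20 °C; HCl work-up
Reagents that add atoms: none
Why: Crossed Claisen condensation in which the lithium enolate of methyl acetate acylates the non-enolisable aryl ester and deprotonation of the β-keto ester drives the equilibrium.

**Step 8**
Reactants: 13 methyl 3-[3,4-bis(triisopropylsilyloxy)phenyl]-3-oxopropanoate; 14 acetone
Product: 15 methyl 2-[3,4-bis(triisopropylsilyloxy)benzoyl]-3-methylbut-2-enoate
Conditions: TiCl4 (2 equiv), pyridine (4 equiv), 14 (5 equiv), THF, 0 → 23 °C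
Reagents that add atoms: none
Why: Knoevenagel condensation of the β-keto ester with a ketone under TiCl4/pyridine activation gives the tetrasubstituted alkylidene β-keto ester, which is the C8=C1 acceptor; no stereocentre is formed.

**Step 9**
Reactants: 9 tert-butyldimethylsilyl enol ether of aldehyde 8; 15 methyl 2-[3,4-bis(triisopropylsilyloxy)benzoyl]-3-methylbut-2-enoate
Product: 18 bicyclic exo-C7 aldehyde, via Michael adduct silyl enol ether 16 (not isolated), via ring-B cyclohexanone keto ester 17 (not isolated)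
Conditions: Tf2NH (5 mol %), toluene, −78 → −30 °C; then KOt-Bu (3 equiv), THF, −78 → 23 °C; 1 M HCl quench
Reagents that add atoms: none
Why: Proposed new method: an acid-initiated silyl triflimide Mukaiyama–Michael addition joins the enol silane carbon C7 of 9 to the fully substituted β-carbon C8 of the alkylidene β-keto ester 15 and hands the silyl group to the new C1 enolate (16); the closest known type is the Mukaiyama–Michael or inverse-demand hetero-Diels–Alder addition of enol ethers to alkylidene 1,3-dicarbonyl compounds. tert-Butoxide then frees the C1 potassium enolate, which closes ring B by a 6-exo-trig Dieckmann attack on the C9 ester (17); the methoxide released enolises the C4 ketone at C3, its only α-CH2, and a second 6-exo-trig Dieckmann attack on the C2 ester closes ring A, the closest known type being the Dieckmann closure of bicyclo[3.3.1]nonane-2,4,9-triones. The first ring closure gives a non-enolisable tricarbonyl compound and is reversible, whereas the second gives the delocalised C2–C3–C4 enolate, so the sequence should be drawn through to 18. C5, set in step 4, is the only controlling element: of the two C1 epimers of 17 only the one whose C2 ester is syn to the C4 acyl group can bridge and the other returns through retro-Dieckmann opening, while C7 carries an aldehyde and should equilibrate under the basic conditions to the equatorial (exo) position of the chair ring B. The step needs C–C bond formation at C7/C8 to outrun protodesilylation of 9 and needs aldol additions of the C3 enolate to the C7 aldehyde to stay reversible, which the aprotic low-temperature conditions and the stabilised final enolate are expected to secure.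

**Step 10**
Reactants: 18 bicyclic exo-C7 aldehyde
Product: 19 C7 2-methoxyethenyl compound (E/Z mixture)
Conditions: MeOCH2PPh3Cl (4 equiv), KN(SiMe3)2 (3.8 equiv), THF, −78 → 0 °C
Reagents that add atoms: (methoxymethyl)triphenylphosphonium chloride (COC[P+](c1ccccc1)(c1ccccc1)c1ccccc1.[Cl-])
Why: Wittig olefination of the aldehyde with the methoxymethylene ylide; the first equivalent of ylide deprotonates the C2/C4 vinylogous acid and so protects it, and the C9 and aroyl ketones are shielded by the quaternary carbons next to them.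

**Step 11**
Reactants: 19 C7 2-methoxyethenyl compound
Product: 20 C7 2-oxoethyl compound
Conditions: 1 M HCl, THF, 0 → 23 °C
Reagents that add atoms: water (O)
Why: Acid-catalysed enol ether hydrolysis (C-protonation, hydration of the oxocarbenium ion, loss of methanol) gives the one-carbon-homologated aldehyde; C7 no longer bears an acidifying group and keeps its configuration, and dilute acid at room temperature should spare the prenyl groups and aryl silyl ethers.

**Step 12**
Reactants: 20 C7 2-oxoethyl compound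
Product: 21 bis(triisopropylsilyl) ether of the target
Conditions: i-PrPPh3I (4 equiv), n-BuLi (3.8 equiv), THF, −78 → 0 °C
Reagents that add atoms: isopropyltriphenylphosphonium iodide (CC(C)[P+](c1ccccc1)(c1ccccc1)c1ccccc1.[I-])
Why: Wittig olefination with the non-stabilised isopropylidene ylide turns the CH2CHO group into the C7 prenyl group; the enol is again protected as its enolate by the excess ylide.

**Step 13**
Reactants: 21 bis(triisopropylsilyl) ether of the target
Product: 22 target CNP0425478.2
Conditions: Bu4NF (2.5 equiv), AcOH (3 equiv), THF, 0 °C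
Reagents that add atoms: none
Why: Fluoride cleaves the two aryl silyl ethers; buffering with acetic acid keeps catechol and enol protonated and should avoid base-induced oxidation of the catechol.

**Compound list**

1 | methyl acetoacetate | COC(=O)CC(C)=O | starting material
2 | prenyl bromide (1-bromo-3-methylbut-2-ene) | CC(C)=CCBr | starting material
3 | methyl 7-methyl-3-oxooct-6-enoate | COC(=O)CC(=O)CCC=C(C)C | intermediate
4 | (S)-lavandulol, (2S)-5-methyl-2-(prop-1-en-2-yl)hex-4-en-1-ol | C=C(C)[C@H](CC=C(C)C)CO | starting material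
5 | (S)-lavandulyl iodide, (3S)-3-(iodomethyl)-2,6-dimethylhepta-1,5-diene | C=C(C)[C@H](CC=C(C)C)CI | intermediate
6 | methyl (2RS)-7-methyl-2-[(2R)-5-methyl-2-(prop-1-en-2-yl)hex-4-en-1-yl]-3-oxooct-6-enoate | C=C(C)[C@H](CC=C(C)C)CC(C(=O)OC)C(=O)CCC=C(C)C | intermediate
7 | acrolein | C=CC=O | starting material
8 | methyl (2S)-7-methyl-2-[(2R)-5-methyl-2-(prop-1-en-2-yl)hex-4-en-1-yl]-3-oxo-2-(3-oxopropyl)oct-6-enoate | C=C(C)[C@H](CC=C(C)C)C[C@](C(=O)OC)(C(=O)CCC=C(C)C)CCC=O | intermediate
9 | methyl (2R)-2-[3-(tert-butyldimethylsilyloxy)prop-2-en-1-yl]-7-methyl-2-[(2R)-5-methyl-2-(prop-1-en-2-yl)hex-4-en-1-yl]-3-oxooct-6-enoate (E/Z mixture; same spatial arrangement at C2 as in 8) | C=C(C)[C@H](CC=C(C)C)C[C@](C(=O)OC)(C(=O)CCC=C(C)C)CC=CO[Si](C)(C)C(C)(C)C | intermediate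
10 | methyl 3,4-dihydroxybenzoate | COC(=O)c1ccc(O)c(O)c1 | starting material
11 | methyl 3,4-bis(triisopropylsilyloxy)benzoate | COC(=O)c1ccc(O[Si](C(C)C)(C(C)C)C(C)C)c(O[Si](C(C)C)(C(C)C)C(C)C)c1 | intermediate
12 | methyl acetate | COC(C)=O | starting material
13 | methyl 3-[3,4-bis(triisopropylsilyloxy)phenyl]-3-oxopropanoate | COC(=O)CC(=O)c1ccc(O[Si](C(C)C)(C(C)C)C(C)C)c(O[Si](C(C)C)(C(C)C)C(C)C)c1 | intermediate
14 | acetone | CC(C)=O | starting material
15 | methyl 2-[3,4-bis(triisopropylsilyloxy)benzoyl]-3-methylbut-2-enoate | COC(=O)C(=C(C)C)C(=O)c1ccc(O[Si](C(C)C)(C(C)C)C(C)C)c(O[Si](C(C)C)(C(C)C)C(C)C)c1 | intermediate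
16 | acyclic Michael adduct of 9 and 15 (C7–C8 bond formed), as the tert-butyldimethylsilyl enol ether of its aroyl ketone; quaternary centre as in 8, C7 epimer mixture | C=C(C)[C@H](CC=C(C)C)C[C@](C(=O)OC)(C(=O)CCC=C(C)C)CC(C=O)C(C)(C)C(C(=O)OC)=C(O[Si](C)(C)C(C)(C)C)c1ccc(O[Si](C(C)C)(C(C)C)C(C)C)c(O[Si](C(C)C)(C(C)C)C(C)C)c1 | intermediate (not isolated)
17 | methyl 1-[3,4-bis(triisopropylsilyloxy)benzoyl]-3-formyl-2,2-dimethyl-5-(5-methylhex-4-enoyl)-5-[(2R)-5-methyl-2-(prop-1-en-2-yl)hex-4-en-1-yl]-6-oxocyclohexane-1-carboxylate; ester on C1 cis to the acyl group on C5, formyl-bearing carbon as epimer mixture | C=C(C)[C@H](CC=C(C)C)C[C@]1(C(=O)CCC=C(C)C)CC(C=O)C(C)(C)[C@@](C(=O)c2ccc(O[Si](C(C)C)(C(C)C)C(C)C)c(O[Si](C(C)C)(C(C)C)C(C)C)c2)(C(=O)OC)C1=O | intermediate (not isolated)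
18 | (1S,5R,7S)-1-[3,4-bis(triisopropylsilyloxy)benzoyl]-2-hydroxy-8,8-dimethyl-3-(3-methylbut-2-en-1-yl)-5-[(2R)-5-methyl-2-(prop-1-en-2-yl)hex-4-en-1-yl]-4,9-dioxobicyclo[3.3.1]non-2-ene-7-carbaldehyde | C=C(C)[C@H](CC=C(C)C)C[C@]12C[C@H](C=O)C(C)(C)[C@](C(=O)c3ccc(O[Si](C(C)C)(C(C)C)C(C)C)c(O[Si](C(C)C)(C(C)C)C(C)C)c3)(C1=O)C(O)=C(CC=C(C)C)C2=O | intermediate
19 | (1S,5R,7R)-1-[3,4-bis(triisopropylsilyloxy)benzoyl]-2-hydroxy-7-(2-methoxyethenyl)-8,8-dimethyl-3-(3-methylbut-2-en-1-yl)-5-[(2R)-5-methyl-2-(prop-1-en-2-yl)hex-4-en-1-yl]bicyclo[3.3.1]non-2-ene-4,9-dione (E/Z mixture; C7 unchanged in space) | C=C(C)[C@H](CC=C(C)C)C[C@]12C[C@H](C=COC)C(C)(C)[C@](C(=O)c3ccc(O[Si](C(C)C)(C(C)C)C(C)C)c(O[Si](C(C)C)(C(C)C)C(C)C)c3)(C1=O)C(O)=C(CC=C(C)C)C2=O | intermediate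
20 | (1S,5R,7R)-1-[3,4-bis(triisopropylsilyloxy)benzoyl]-2-hydroxy-8,8-dimethyl-3-(3-methylbut-2-en-1-yl)-5-[(2R)-5-methyl-2-(prop-1-en-2-yl)hex-4-en-1-yl]-7-(2-oxoethyl)bicyclo[3.3.1]non-2-ene-4,9-dione | C=C(C)[C@H](CC=C(C)C)C[C@]12C[C@H](CC=O)C(C)(C)[C@](C(=O)c3ccc(O[Si](C(C)C)(C(C)C)C(C)C)c(O[Si](C(C)C)(C(C)C)C(C)C)c3)(C1=O)C(O)=C(CC=C(C)C)C2=O | intermediate
21 | (1S,5R,7S)-1-[3,4-bis(triisopropylsilyloxy)benzoyl]-2-hydroxy-8,8-dimethyl-3,7-bis(3-methylbut-2-en-1-yl)-5-[(2R)-5-methyl-2-(prop-1-en-2-yl)hex-4-en-1-yl]bicyclo[3.3.1]non-2-ene-4,9-dione | C=C(C)[C@H](CC=C(C)C)C[C@]12C[C@H](CC=C(C)C)C(C)(C)[C@](C(=O)c3ccc(O[Si](C(C)C)(C(C)C)C(C)C)c(O[Si](C(C)C)(C(C)C)C(C)C)c3)(C1=O)C(O)=C(CC=C(C)C)C2=O | intermediate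
22 | (1S,5R,7S)-1-(3,4-dihydroxybenzoyl)-2-hydroxy-8,8-dimethyl-3,7-bis(3-methylbut-2-en-1-yl)-5-[(2R)-5-methyl-2-(prop-1-en-2-yl)hex-4-en-1-yl]bicyclo[3.3.1]non-2-ene-4,9-dione (CNP0425478.2) | C=C(C)[C@H](CC=C(C)C)C[C@]12C[C@H](CC=C(C)C)C(C)(C)[C@](C(=O)c3ccc(O)c(O)c3)(C1=O)C(O)=C(CC=C(C)C)C2=O | target

**Step count and risks**

Total step count: 13. Longest linear sequence: 9 steps (2, 3, 4, 5, 9, 10, 11, 12, 13; the branch through step 1 is equally long).

Steps most likely to fail:

1. Step 9 (proposed cascade). Several processes can go wrong: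
   - C–C bond formation at the fully substituted C8 may be too slow, so that 9 is lost by protodesilylation.
   - In the anionic stage the C3 enolate may condense irreversibly with the C7 aldehyde.
   - Alkoxide may cleave the aroyl group from 17 by retro-Claisen reaction.
   - Retro-Michael loss of the three-carbon arm may erode C5.

   Fallback (known reaction types, stepwise, aldehyde masked). It sets out from 9 and 15 and comes back at 18. A thermal inverse-electron-demand hetero-Diels–Alder reaction (toluene, 110 °C, or 10 kbar at 23 °C) between the enol ether and the aroyl C=O/C1=C8 oxadiene gives the 2-silyloxy-3,4-dihydro-2H-pyran cycloadduct F1. Camphorsulfonic acid in MeOH/HC(OMe)3 opens it to the acyclic dimethyl acetal keto ester F2. KOt-Bu in THF performs the two Dieckmann closures on this aldehyde-free substrate to give the bicyclic C7 dimethyl acetal F3. Pyridinium p-toluenesulfonate in wet acetone and then DBU unmask the aldehyde and equilibrate it to the exo position, which is 18.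

2. Step 4. Addition to the hindered α-carbon may be slow, and the facial selectivity at the new quaternary centre may be poor if the chiral lavandulyl arm opposes the catalyst. Fallback, setting out from 6 and coming back at 8: asymmetric phase-transfer allylation (allyl bromide, an N-spiro C2-symmetric binaphthyl quaternary ammonium bromide, CsOH·H2O, toluene, −40 °C) gives the C5-allyl keto ester F4. An aldehyde-selective Wacker oxidation of its only monosubstituted alkene (PdCl2(PhCN)2, CuCl2·2H2O, AgNO2, O2, t-BuOH/MeNO2) then gives 8.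

3. Step 8. Conversion may be low because the ketone is a poor Knoevenagel partner and the hindered aldol-type adduct reverts. Fallback, setting out from 11 and coming back at 15: the lithium dienolate of methyl 3-methylbut-2-enoate (LiN(i-Pr)2, THF, −78 °C) is acylated at its α-carbon by ester 11 (crossed Claisen condensation) to give the deconjugated keto ester methyl 2-[3,4-bis(triisopropylsilyloxy)benzoyl]-3-methylbut-3-enoate F5. Catalytic DBU in CH2Cl2 then moves the double bond into conjugation to give 15.

**Further compounds**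

F1 | step 9 | methyl 6-[3,4-bis(triisopropylsilyloxy)phenyl]-2-(tert-butyldimethylsilyloxy)-4,4-dimethyl-3-[(quaternary keto ester of 8)methyl]-3,4-dihydro-2H-pyran-5-carboxylate (hetero-Diels–Alder adduct of 9 and 15; ring stereocentres as mixture) | C=C(C)[C@H](CC=C(C)C)C[C@](C(=O)OC)(C(=O)CCC=C(C)C)CC1C(O[Si](C)(C)C(C)(C)C)OC(c2ccc(O[Si](C(C)C)(C(C)C)C(C)C)c(O[Si](C(C)C)(C(C)C)C(C)C)c2)=C(C(=O)OC)C1(C)C
F2 | step 9 | acyclic Michael adduct of 8 and 15 as its dimethyl acetal (β-keto ester form; C7 and C1 as mixtures) | C=C(C)[C@H](CC=C(C)C)C[C@](C(=O)OC)(C(=O)CCC=C(C)C)CC(C(OC)OC)C(C)(C)C(C(=O)OC)C(=O)c1ccc(O[Si](C(C)C)(C(C)C)C(C)C)c(O[Si](C(C)C)(C(C)C)C(C)C)c1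
F3 | step 9 | dimethyl acetal of bicyclic aldehyde 18 (C7 epimer mixture) | C=C(C)[C@H](CC=C(C)C)C[C@]12CC(C(OC)OC)C(C)(C)[C@](C(=O)c3ccc(O[Si](C(C)C)(C(C)C)C(C)C)c(O[Si](C(C)C)(C(C)C)C(C)C)c3)(C1=O)C(O)=C(CC=C(C)C)C2=O
F4 | step 4 | methyl (2S)-7-methyl-2-[(2R)-5-methyl-2-(prop-1-en-2-yl)hex-4-en-1-yl]-3-oxo-2-(prop-2-en-1-yl)oct-6-enoate | C=C(C)[C@H](CC=C(C)C)C[C@](C(=O)OC)(C(=O)CCC=C(C)C)CC=C
F5 | step 8 | methyl 2-[3,4-bis(triisopropylsilyloxy)benzoyl]-3-methylbut-3-enoate | C=C(C)C(C(=O)OC)C(=O)c1ccc(O[Si](C(C)C)(C(C)C)C(C)C)c(O[Si](C(C)C)(C(C)C)C(C)C)c1
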